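(The numbers in the tables stem from a simulated flask for an exercise, noise included.)

At 2.0 min I want the fraction of free monomer in chains in each flask. I work with the fraction left, f, through its exponent −ln f; monomer in chains is then one minus f.

| flask | free monomer | pre-initiator | remark | time |
|---|---|---|---|---|
| north-east | 0.14 M | 2 mol% | run made earlier |  |
| north | 0.39 M | 2 mol% | run made earlier |  |
| west | 1.3 M | 2 mol% | run made earlier |  |
| Sunday's | 0.50 M | 2 mol% |  | 2.0 min |
| Wednesday's | 1.5 M | 1.2 mol% |  | 2.0 min |
| Friday's | 0.15 M | 4 mol% |  | 2.0 min |
| Saturday's | 0.12 M | 1.2 mol% |  | 2.0 min |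

| run | time / s | monomer in chains / % | free monomer / % |
|---|---|---|---|
| north-east | 10.0 | 0 | 99.9 |
| north-east | 12.0 | 0.1 | 99.5 |
| north-east | 25.0 | 0.5 | 99.7 |
| north-east | 40.0 | 1.1 | 99.4 |
| north-east | 80.0 | 4.5 | 95.9 |
| north | 10.0 | 0 | 99.7 |
| north | 12.0 | 0 | 99.4 |
| north | 25.0 | 1.4 | 98.9 |
| north | 40.0 | 3.4 | 96.8 |
| north | 80.0 | 11.0 | 89.3 |
| west | 10.0 | 0.5 | 100.0 |
| west | 12.0 | 0.7 | 99.1 |
| west | 25.0 | 4.0 | 96.6 |
| west | 40.0 | 10.1 | 90.5 |
| west | 80.0 | 32.0 | 67.4 |

(scatter of a reading: 0.3 percentage points)

- ranking by amount of monomer in chains, in percent of the free monomer charged, from high to low, at 2.0 min (Sunday's / Wednesday's / Friday's / Saturday's)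
- the amount of monomer in chains, in percent of the free monomer charged of the flask you put first, at 2.0 min
- the amount of monomer in chains, in percent of the free monomer charged of the flask you put last, at 2.0 min

- the numbers in the tables scatter with a standard deviation of 0.3 percentage points
- steps under discussion: pre-initiator -> initiator; free monomer + living end -> monomer in chains + living end; free monomer + initiator -> living end + monomer in chains

Take first the main step, free monomer + living end, with a fixed number of living ends. Then f falls by the same factor in each equal time, so the exponent grows in step with time and the free monomer charge drops out. Now add a steady supply of living ends from pre-initiator. The ends grow with time and with the pre-initiator charge, so the exponent grows as the square of time and in proportion to that charge.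

The west run shows the square: the exponent goes from 0.0998 at 40.0 s to 0.395 at 80.0 s, a factor of 3.95. The charge shows at 80.0 s: exponent per molar pre-initiator charge reads 15.0 M⁻¹, 14.5 M⁻¹ and 15.2 M⁻¹ in the north-east, north and west runs, while free monomer runs from 0.14 M to 1.3 M. So I carry one number, G, the exponent per molar pre-initiator charge at the time of reading, scaled from the last west reading by the square of time: 34.1 M⁻¹.

Then the rest. Capture of initiator by free monomer can show as a delay at low free monomer, but the north-east reading of that number lies as near the west one as a scatter of 0.3 percentage points allows. Use of pre-initiator slows the supply, so I expect G to read high at 2.0 min. My order is that of the molar pre-initiator charges: 0.0180 M for Wednesday's, 0.0100 M for Sunday's, 0.00600 M for Friday's and 0.00144 M for Saturday's. G gives 45.9% for Wednesday's and 4.80% for Saturday's.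

The forecast has Wednesday's > Sunday's > Friday's > Saturday's, with 43% and 4.4%, below my values, and its remark is “slight sag by 80 s suggests pre-initiator depletion”.

The flask gives Wednesday's > Sunday's > Friday's > Saturday's, with 43.4% for Wednesday's and 4.35% for Saturday's.

    pre-initiator → initiator (k = 0.00540 s⁻¹)
    free monomer + living end → monomer in chains + living end, rate k2*[living end]*[free monomer] (k = 1.00 M⁻¹ s⁻¹)
    free monomer + initiator → living end + monomer in chains (k = 0.830 M⁻¹ s⁻¹)

Read back, Wednesday's gives 31.6 M⁻¹ in place of G, lower than the 34.1 M⁻¹ carried from the west run. In Wednesday's at 1.27 min, initiator has a half-life of 0.71 s by capture against 2.1 min for pre-initiator by its own step; on the way to living ends, pre-initiator → initiator is there the rate-limiting step. With 2 mol% of pre-initiator in Wednesday's recipe, the read-back number gives 61.3%, and that neighbour stands at 61.2%.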